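**Retrosynthetic overview**
1. The target comes from global O-demethylation of its tri-O-methyl ether, a 19-membered macrocycle.
2. The 19-membered ring comes from a double SO2-extrusive ring contraction (21 → 20 → 19) of a bis-sulfone macrocycle. Both ArCH2–CH2Ar bonds are made in this step.
3. The 21-membered ring is the only ring formed. It is closed by stitching the ring A and ring D benzylic bromides with sulfide, then oxidising at sulfur. The ring B/ring C sulfone is already in place and shields its CH2 groups during the bromination.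
4. The open chain comes from Ullmann coupling of p-cresol (ring D) onto the ring C dibromide, followed by methoxylation. The ring B–CH2SO2CH2–ring C link comes from a benzylic sulfinate and a benzylic bromide.
5. The ring A–O–ring B phenol comes from m-cresol and 3-bromotoluene, then ortho-lithiation and oxidation. The ring C bromide comes from p-cresol and three equivalents of Br2.

Ring labels: A is the monophenol ring, B the meta-linked unsubstituted ring, C the catechol ring, and D the para-linked ring.

Assumption: the SMILES carries no stereocentre, axis or plane descriptor. The 19-membered ring is taken as conformationally mobile, so the target is treated as achiral and no stereocontrol is needed.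

**Step 1**
Reactants: 1 m-cresol (3-methylphenol); 2 3-bromotoluene
Product: 3 bis(3-methylphenyl) ether
Conditions: CuI (5 mol%), picolinic acid (10 mol%), K3PO4, DMSO, 90 °C
Reagents that add atoms: none
Why: This is a ligand-accelerated Ullmann diaryl ether synthesis between an unhindered phenol and an unhindered aryl bromide, with no other reactive site in either partner.

**Step 2**
Reactants: 3 bis(3-methylphenyl) ether
Product: 6 4-methyl-2-(3-methylphenoxy)phenol, via aryllithium 4 (not isolated), via dimethyl boronate 5 (not isolated)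
Conditions: n-BuLi (1.05 equiv), THF, 0 °C to rt; B(OMe)3, −78 °C to rt; 30% H2O2, 0 °C to rt
Reagents that add atoms: n-butyllithium [Li]CCCC (lithium of 4); trimethyl borate COB(OC)OC (boron group of 5); hydrogen peroxide OO (oxygen of 6)
Why: Directed ortho-metalation by the ether oxygen goes to the open ortho carbon para to CH3 (the other ortho carbon is wedged between OAr and CH3, and the two rings of 3 are equivalent, so one monolithio species forms), and borylation followed by peroxide oxidation turns C–Li into C–OH.

**Step 3**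
Reactants: 7 p-cresol (4-methylphenol)
Product: 9 2,6-dibromo-4-(bromomethyl)phenol, via 2,6-dibromo-4-methylphenol 8 (not isolated)
Conditions: Br2 (2.0 equiv), 1,2-dichlorobenzene, 35 °C; then Br2 (1.0 equiv), 150 °C
Reagents that add atoms: bromine BrBr
Why: Electrophilic aromatic bromination fills both ortho positions of the phenol, and the third equivalent then brominates the side chain, which is the classical hot bromination of 2,6-dihalo-4-methylphenols to 4-hydroxybenzyl bromides.

**Step 4**
Reactants: 6 4-methyl-2-(3-methylphenoxy)phenol; 9 2,6-dibromo-4-(bromomethyl)phenol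
Product: 12 2,6-dibromo-4-({[3-(2-hydroxy-5-methylphenoxy)benzyl]sulfonyl}methyl)phenol, via dipotassium dianion 10 (not isolated), via potassium sulfinate 11 (not isolated)
Conditions: n-BuLi and KOtBu (2.2 equiv each), 2,2,6,6-tetramethylpiperidine (TMP-H, 1.1 equiv), THF, −78 to −40 °C; SO2 (THF solution), −78 °C to rt; AcOH (3.3 equiv), concentrate; 9, DMF, rt
Reagents that add atoms: sulfur dioxide O=S=O; potassium tert-butoxide CC(C)(C)[O-].[K+] (potassium of 10 and 11)
Why: Lateral benzylic metalation with the mixed lithium/potassium amide superbase is under thermodynamic control, so after O–H deprotonation only the ring B methyl (meta to aryloxy) is metalated and not the ring A methyl (para to phenoxide); SO2 insertion then gives the sulfinate, which is S-alkylated by 9 (SN2 or 1,6-addition to its quinone methide) while the re-protonated phenol stays inert.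

**Step 5**
Reactants: 12 bis-phenol sulfone
Product: 13 1,3-dibromo-2-methoxy-5-({[3-(2-methoxy-5-methylphenoxy)benzyl]sulfonyl}methyl)benzene
Conditions: MeI (3 equiv), K2CO3, DMF, 40 °C
Reagents that add atoms: iodomethane CI
Why: This is a Williamson O-methylation of both phenols, and K2CO3 is far too weak to deprotonate the sulfone CH2 groups.

**Step 6**
Reactants: 13 dibromo sulfone; 7 p-cresol
Product: 15 1,2-dimethoxy-5-({[3-(2-methoxy-5-methylphenoxy)benzyl]sulfonyl}methyl)-3-(4-methylphenoxy)benzene, via bromo diaryl ether 14 (not isolated)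
Conditions: 7 (1.05 equiv), CuI (20 mol%), N,N-dimethylglycine (40 mol%), Cs2CO3, DMF, 110 °C; then NaOMe (5 equiv, 25% in MeOH), 110 °C
Reagents that add atoms: sodium methoxide C[O-].[Na+]
Why: Ullmann coupling occurs at one of two equivalent C–Br bonds (the first aryloxy group slows a second substitution), and copper-catalysed methoxylation of the remaining C–Br bond follows in the same pot, with the sulfone and ethers inert.

**Step 7**
Reactants: 15 open-chain sulfone with two methyl termini
Product: 16 bis(bromomethyl) compound (CH2Br on ring A para to OMe and on ring D para to OAr)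
Conditions: BrCCl3 (6 equiv), benzophenone (10 mol%), 365 nm LED, PhCF3, 30 °C; used crude
Reagents that add atoms: bromotrichloromethane BrC(Cl)(Cl)Cl
Why: In this Wohl–Ziegler-type radical-chain benzylic bromination BrCCl3 delivers bromine without free Br2 or HBr, so the electron-rich rings are not ring-brominated, and the sulfone-flanked CH2 groups are polarity-mismatched with the electrophilic CCl3 radical, which leaves only the two donor-activated methyl groups to react.

**Step 8**
Reactants: 16 bis(bromomethyl) compound
Product: 18 21-membered bis-sulfone macrocycle (tri-O-methyl), via thia-macrocycle 17 (not isolated)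
Conditions: Na2S·9H2O (1.0 equiv), DMF, rt, syringe-pump co-addition (final 1 mM); aqueous work-up; crude, mCPBA (2.2 equiv), CH2Cl2, 0 °C
Reagents that add atoms: sodium sulfide (as nonahydrate) [Na+].[Na+].[S-2]; 3-chloroperoxybenzoic acid OOC(=O)c1cccc(Cl)c1
Why: Classical high-dilution thiacyclophane closure by double SN2 of sulfide on two activated benzylic bromides gives an unstrained 21-membered ring, and peracid oxidation of the crude sulfide brings both bridges to the sulfone level.

**Step 9**
Reactants: 18 21-membered bis-sulfone macrocycle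
Product: 20 19-membered tri-O-methyl macrocycle, via 20-membered monosulfone 19 (not isolated)
Conditions: Ni(cod)2 (20 mol%), IPr [1,3-bis(2,6-diisopropylphenyl)imidazol-2-ylidene] (40 mol%), m-xylene (2 mM), 130 °C, continuous argon sparge
Reagents that add atoms: none
Why: Proposed new method: zerovalent nickel inserts into a benzylic C–SO2 bond to give an eta-3-benzyl nickel sulfinate, loss of SO2 (swept out by argon) leaves a bis(benzyl) divalent nickel macrocycle with no beta-hydrogens, and C(sp3)–C(sp3) reductive elimination closes the ring one atom smaller, so two turnovers take the ring from 21 through 20 to 19 members and make both ArCH2–CH2Ar bonds in a stepwise, non-concerted ring contraction; the closest known reaction types are the nickel-catalysed intramolecular desulfitative coupling of diaryl sulfones to biaryls and the desulfonylative cross-coupling of benzylic sulfones, neither shown for bis-benzylic sulfones or for macrocycles.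

**Step 10**
Reactants: 20 19-membered tri-O-methyl macrocycle
Product: 21 target CNP0495401.0
Conditions: BBr3 (4 equiv), CH2Cl2, −78 °C to rt; H2O
Reagents that add atoms: none
Why: Lewis-acid aryl methyl ether cleavage with BBr3 removes the three methyl groups while the diaryl ethers and bibenzyl bridges are untouched, and there is no stereocentre to set or lose.

**Compound list**
1 | m-cresol | Cc1cccc(O)c1 | starting material
2 | 3-bromotoluene | Cc1cccc(Br)c1 | starting material
3 | bis(3-methylphenyl) ether | Cc1cccc(Oc2cccc(C)c2)c1 | intermediate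
4 | [4-methyl-2-(3-methylphenoxy)phenyl]lithium | [Li]c1ccc(C)cc1Oc1cccc(C)c1 | intermediate
5 | dimethyl [4-methyl-2-(3-methylphenoxy)phenyl]boronate | COB(OC)c1ccc(C)cc1Oc1cccc(C)c1 | intermediate
6 | 4-methyl-2-(3-methylphenoxy)phenol | Cc1ccc(O)c(Oc2cccc(C)c2)c1 | intermediate
7 | p-cresol | Cc1ccc(O)cc1 | starting material
8 | 2,6-dibromo-4-methylphenol | Cc1cc(Br)c(O)c(Br)c1 | intermediate
9 | 2,6-dibromo-4-(bromomethyl)phenol | Oc1c(Br)cc(CBr)cc1Br | intermediate
10 | dipotassium salt of 6 (phenoxide on ring A, benzylic carbanion on ring B) | [K+].[K+].[CH2-]c1cccc(Oc2cc(C)ccc2[O-])c1 | intermediate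
11 | potassium [3-(2-hydroxy-5-methylphenoxy)phenyl]methanesulfinate | [K+].[O-]S(=O)Cc1cccc(Oc2cc(C)ccc2O)c1 | intermediate
12 | 2,6-dibromo-4-({[3-(2-hydroxy-5-methylphenoxy)benzyl]sulfonyl}methyl)phenol | Cc1ccc(O)c(Oc2cccc(CS(=O)(=O)Cc3cc(Br)c(O)c(Br)c3)c2)c1 | intermediate
13 | 1,3-dibromo-2-methoxy-5-({[3-(2-methoxy-5-methylphenoxy)benzyl]sulfonyl}methyl)benzene | Cc1ccc(OC)c(Oc2cccc(CS(=O)(=O)Cc3cc(Br)c(OC)c(Br)c3)c2)c1 | intermediate
14 | 1-bromo-2-methoxy-5-({[3-(2-methoxy-5-methylphenoxy)benzyl]sulfonyl}methyl)-3-(4-methylphenoxy)benzene | Cc1ccc(Oc2cc(CS(=O)(=O)Cc3cccc(Oc4cc(C)ccc4OC)c3)cc(Br)c2OC)cc1 | intermediate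
15 | 1,2-dimethoxy-5-({[3-(2-methoxy-5-methylphenoxy)benzyl]sulfonyl}methyl)-3-(4-methylphenoxy)benzene | Cc1ccc(Oc2cc(CS(=O)(=O)Cc3cccc(Oc4cc(C)ccc4OC)c3)cc(OC)c2OC)cc1 | intermediate
16 | bis(bromomethyl) analogue of 15 (both CH3 replaced by CH2Br) | BrCc1ccc(Oc2cc(CS(=O)(=O)Cc3cccc(Oc4cc(CBr)ccc4OC)c3)cc(OC)c2OC)cc1 | intermediate
17 | 21-membered macrocycle, ring A–CH2SCH2–ring D and ring B–CH2SO2CH2–ring C, tri-O-methyl | COc1ccc2cc1Oc1cccc(c1)CS(=O)(=O)Cc1cc(OC)c(OC)c(c1)Oc1ccc(cc1)CSC2 | intermediate
18 | 21-membered bis-sulfone macrocycle, tri-O-methyl | COc1ccc2cc1Oc1cccc(c1)CS(=O)(=O)Cc1cc(OC)c(OC)c(c1)Oc1ccc(cc1)CS(=O)(=O)C2 | intermediate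
19 | 20-membered monosulfone macrocycle (ring B–CH2CH2–ring C formed, ring A/ring D sulfone left) | COc1ccc2cc1Oc1cccc(c1)CCc1cc(OC)c(OC)c(c1)Oc1ccc(cc1)CS(=O)(=O)C2 | intermediate
20 | 19-membered tri-O-methyl ether of the target | COc1ccc2cc1Oc1cccc(c1)CCc1cc(OC)c(OC)c(c1)Oc1ccc(cc1)CC2 | intermediate
21 | CNP0495401.0 (achiral as drawn) | Oc1ccc2cc1Oc1cccc(c1)CCc1cc(O)c(O)c(c1)Oc1ccc(cc1)CC2 | target

**Total steps:** 10. **Longest linear sequence:** 9 (steps 1, 2, 4, 5, 6, 7, 8, 9, 10).

**Steps most likely to fail**

*Step 9 (new reaction).* The risks are binding of SO2 to nickel, escape of benzyl radicals to oligomers, and nickel insertion into aryl C–O bonds.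
- The fallback uses known chemistry. It sets out from 18 and rejoins the route at 20.
- A double Ramberg–Bäcklund reaction (KOH on alumina, CBr2F2, t-BuOH/CH2Cl2, rt) gives the 19-membered macrocyclic bis-stilbene F10 as an E/Z mixture.
- Hydrogenation (H2, Pd/C, EtOAc) erases the alkene geometry and gives 20.

*Step 4.* The risks are incomplete or ring-directed metalation of the phenoxide, poor SO2 capture, and O-alkylation.
- The fallback uses known chemistry. It sets out from 1, with 9 and 7 as partners, and rejoins the route at 13.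
- Acetylation of 1 (Ac2O, pyridine) gives 3-methylphenyl acetate F1.
- Wohl–Ziegler bromination (NBS, AIBN, PhCF3, reflux) gives 3-(bromomethyl)phenyl acetate F2.
- Compound 9 with HOCH2SO2Na and K2CO3 in DMF gives, through its quinone methide, sodium (3,5-dibromo-4-hydroxyphenyl)methanesulfinate F3.
- F3 is S-alkylated in the same pot by F2 to 3-{[(3,5-dibromo-4-hydroxybenzyl)sulfonyl]methyl}phenyl acetate F4.
- MeI/K2CO3 in acetone gives 3-{[(3,5-dibromo-4-methoxybenzyl)sulfonyl]methyl}phenyl acetate F5.
- K2CO3/MeOH frees 3-{[(3,5-dibromo-4-methoxybenzyl)sulfonyl]methyl}phenol F6.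
- Separately, 7 is iodinated (NIS, catalytic TsOH, MeCN) to 2-iodo-4-methylphenol F7 and methylated (MeI, K2CO3) to 2-iodo-4-methylanisole F8.
- Ullmann coupling of F6 with F8 (CuI, picolinic acid, K3PO4, DMSO, 80 °C) reacts at the C–I bond only and gives 13.

*Step 8.* The risks are oligomerisation in the two-component closure and solvolysis of the labile ring A bromide.
- The fallback uses known chemistry. It sets out from 16 and rejoins the route at 17.
- KSAc (1.0 equiv, acetone, 0 °C) converts one terminus into the bromo thioacetate F9. It is drawn with sulfur on the ring A side, and the other regioisomer leads to the same ring.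
- Slow addition of F9 to K2CO3 in MeOH/THF unmasks the thiolate, which closes the ring in a unimolecular step to 17.
- Oxidation as in step 8 then gives 18.

**Further compounds**
F1 | step 4 | 3-methylphenyl acetate | CC(=O)Oc1cccc(C)c1
F2 | step 4 | 3-(bromomethyl)phenyl acetate | CC(=O)Oc1cccc(CBr)c1
F3 | step 4 | sodium (3,5-dibromo-4-hydroxyphenyl)methanesulfinate | [Na+].[O-]S(=O)Cc1cc(Br)c(O)c(Br)c1
F4 | step 4 | 3-{[(3,5-dibromo-4-hydroxybenzyl)sulfonyl]methyl}phenyl acetate | CC(=O)Oc1cccc(CS(=O)(=O)Cc2cc(Br)c(O)c(Br)c2)c1
F5 | step 4 | 3-{[(3,5-dibromo-4-methoxybenzyl)sulfonyl]methyl}phenyl acetate | CC(=O)Oc1cccc(CS(=O)(=O)Cc2cc(Br)c(OC)c(Br)c2)c1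
F6 | step 4 | 3-{[(3,5-dibromo-4-methoxybenzyl)sulfonyl]methyl}phenol | Oc1cccc(CS(=O)(=O)Cc2cc(Br)c(OC)c(Br)c2)c1
F7 | step 4 | 2-iodo-4-methylphenol | Cc1ccc(O)c(I)c1
F8 | step 4 | 2-iodo-4-methylanisole | COc1ccc(C)cc1I
F9 | step 8 | bromo thioacetate of 16 (AcS–CH2 on ring A, CH2Br on ring D) | CC(=O)SCc1ccc(OC)c(Oc2cccc(CS(=O)(=O)Cc3cc(OC)c(OC)c(Oc4ccc(CBr)cc4)c3)c2)c1
F10 | step 9 | 19-membered macrocyclic bis-stilbene, tri-O-methyl, E/Z mixture | COc1ccc2cc1Oc1cccc(c1)C=Cc1cc(OC)c(OC)c(c1)Oc1ccc(cc1)C=C2
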